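**Strategy**

Everything rests on cutting ring B at two neighbouring bonds, C4–O and C3–CH2(prenyl), which sit directly beside the C2 methoxy group; this contiguous C2/C3/C4 pattern is what a 3-methoxyaryne spanning C3–C4 delivers. In one operation the aryne, released from 1-bromo-4-fluoro-2-methoxybenzene by lithiation between fluorine and methoxy and loss of LiF, should accept a silylethoxide oxygen at C4 and, through the resulting C3 aryl-metal, the prenyl group, while the C1 bromide is kept as the handle for the propenone chain. A Heck coupling with a bis-silylated ring A aryl vinyl ketone and one fluoride-mediated deprotection then complete the chalcone.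

Key step: step 5

Remark on the chemistry: ring B is numbered as in the target throughout (C1 carries the propenone chain or the bromine that stands in for it, C2 the methoxy group, C3 the prenyl group, C4 the oxygen). Alcohol 4 is racemic and its stereocentre disappears in step 3, so the only stereochemical element of the target, the E alkene, is set in step 6.

**Route**

Step 1
Reactants: 1 3,4-dihydroxybenzaldehyde
Product: 2 3,4-bis(tert-butyldimethylsilyloxy)benzaldehyde
Conditions: TBSCl (2.4 equiv), imidazole (5 equiv), DMF, rt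
Reagents that add atoms: tert-butyldimethylsilyl chloride, CC(C)(C)[Si](C)(C)Cl
Why: Imidazole-promoted silylation of phenols with a silyl chloride converts both acidic catechol hydroxyls into aryl silyl ethers and leaves the aldehyde untouched.

Step 2
Reactants: 2 3,4-bis(tert-butyldimethylsilyloxy)benzaldehyde; 3 vinylmagnesium bromide (CH2=CHMgBr)
Product: 4 racemic 1-[3,4-bis(tert-butyldimethylsilyloxy)phenyl]prop-2-en-1-ol
Conditions: CH2=CHMgBr (1.2 equiv), THF, −78 → 0 °C; then H2O (NH4Cl buffer)
Reagents that add atoms: none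
Why: Grignard 1,2-addition to an aromatic aldehyde is fast at low temperature and compatible with aryl silyl ethers, and the new carbinol centre, formed without control as the racemate, is erased by the oxidation in step 3.

Step 3
Reactants: 4 racemic 1-[3,4-bis(tert-butyldimethylsilyloxy)phenyl]prop-2-en-1-ol
Product: 5 1-[3,4-bis(tert-butyldimethylsilyloxy)phenyl]prop-2-en-1-one
Conditions: MnO2 (activated, excess), CH2Cl2, rt; product stored cold and used promptly
Reagents that add atoms: none
Why: MnO2 oxidation is selective for an alcohol that is both allylic and benzylic, runs under neutral conditions that spare the silyl ethers, and leaves the vinyl group intact.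

Step 4
Reactants: 6 2-(trimethylsilyl)ethanol
Product: 7 lithium 2-(trimethylsilyl)ethoxide (titrated THF stock solution, used directly)
Conditions: n-BuLi (1.00 equiv, titrated), THF, −78 → 0 °C
Reagents that add atoms: n-butyllithium, [Li]CCCC
Why: Simple acid–base metalation of an alcohol by an alkyllithium is quantitative, and exact stoichiometry leaves neither free alcohol, which would quench the aryllithium of step 5, nor free n-BuLi, which would exchange the C1 bromide of 8.

Step 5
Reactants: 8 1-bromo-4-fluoro-2-methoxybenzene; 7 lithium 2-(trimethylsilyl)ethoxide; 9 prenyl bromide (1-bromo-3-methylbut-2-ene)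
Product: 14 1-bromo-2-methoxy-3-(3-methylbut-2-en-1-yl)-4-[2-(trimethylsilyl)ethoxy]benzene, via ortho-lithiated fluoroarene 10 (not isolated), via 3-methoxyaryne 11 (not isolated), via dialkoxyaryllithium 12 (not isolated), via arylcopper 13 (not isolated)
Conditions: LiNC9H18 (lithium 2,2,6,6-tetramethylpiperidide, 1.1 equiv, from 2,2,6,6-tetramethylpiperidine and n-BuLi), THF, −78 °C, 1 h; slow cannulation into 7 (4 equiv), THF, −20 → 0 °C; CuBr·SMe2 (1.2 equiv), −40 °C; 9 (5 equiv), −40 → 0 °C; aq. NH4Cl/NH3
Reagents that add atoms: none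
Why: Proposed new method: LiNC9H18 removes the C3 hydrogen of 8, the most acidic one because fluorine and methoxy flank it, and on warming 10 expels LiF to give the C3–C4 aryne 11; the oxygen of 7 then adds at C4 so that the carbanion develops at C3, where the adjacent C2 oxygen stabilises it inductively and two ether oxygens chelate lithium (12), and transfer to copper (13) is followed by SN2 displacement on 9 at its primary carbon. The closest known reaction type is the three-component coupling of an aryne from an ortho-lithiated haloarene with a lithium amide, thiolate or carbanion followed by electrophilic quench of the new aryllithium; the untested element is an alkoxide as the adding nucleophile. No ring is closed and no stereocentre is formed. The step needs regioselective addition across C3–C4, which the C2 methoxy group secures by polarising and distorting the aryne toward attack at the remote terminus, and it needs the alkoxide to outcompete self-addition of 10 to 11, which is addressed by completing the lithiation at −78 °C and then feeding cold 10 slowly into an excess of 7 at the temperature of LiF loss. Bromine is kept at C1 because it resists the amide base and the arylcopper yet is reactive enough for the palladium step, and copper keeps the allylation at the primary terminus of 9.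

Step 6
Reactants: 14 1-bromo-2-methoxy-3-(3-methylbut-2-en-1-yl)-4-[2-(trimethylsilyl)ethoxy]benzene; 5 1-[3,4-bis(tert-butyldimethylsilyloxy)phenyl]prop-2-en-1-one
Product: 15 (E)-1-[3,4-bis(tert-butyldimethylsilyloxy)phenyl]-3-{2-methoxy-3-(3-methylbut-2-en-1-yl)-4-[2-(trimethylsilyl)ethoxy]phenyl}prop-2-en-1-one
Conditions: Pd2(dba)3 (tris(dibenzylideneacetone)dipalladium, 2.5 mol %), [HP(t-Bu)3]BF4 (6 mol %), Cy2NMe (1.5 equiv), 5 (1.5 equiv), 1,4-dioxane, 60 °C
Reagents that add atoms: none
Why: In this Mizoroki–Heck reaction zerovalent palladium carrying the bulky, electron-rich P(t-Bu)3 should insert into the electron-rich, ortho-substituted C1–Br bond at mild temperature, and syn-carbopalladation of the terminal carbon of 5 followed by syn-β-hydride elimination from the rotamer with aryl and acyl groups apart gives the E enone, while the trisubstituted prenyl alkene does not compete and the silyl groups are inert to the hindered amine.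

Step 7
Reactants: 15 (E)-1-[3,4-bis(tert-butyldimethylsilyloxy)phenyl]-3-{2-methoxy-3-(3-methylbut-2-en-1-yl)-4-[2-(trimethylsilyl)ethoxy]phenyl}prop-2-en-1-one
Product: 16 Licoagrochalcone C, (E)-1-(3,4-dihydroxyphenyl)-3-[4-hydroxy-2-methoxy-3-(3-methylbut-2-en-1-yl)phenyl]prop-2-en-1-one
Conditions: Bu4NF (6 equiv), THF, 0 → 50 °C, Ar; then AcOH, H2O
Reagents that add atoms: none
Why: Fluoride-induced desilylation cleaves both aryl silyl ethers at silicon and fragments the trimethylsilylethyl ether by β-elimination to ethene, Me3SiF and the C4 phenoxide, a good leaving group because it is conjugated with the enone, and the absence of acid keeps the ortho-prenyl phenol from cyclising to a chroman while argon protects the catechol.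

**Compound list**

1 | 3,4-dihydroxybenzaldehyde | O=Cc1ccc(O)c(O)c1 | starting material
2 | 3,4-bis(tert-butyldimethylsilyloxy)benzaldehyde | O=Cc1ccc(O[Si](C)(C)C(C)(C)C)c(O[Si](C)(C)C(C)(C)C)c1 | intermediate
3 | vinylmagnesium bromide | C=C[Mg]Br | starting material
4 | racemic 1-[3,4-bis(tert-butyldimethylsilyloxy)phenyl]prop-2-en-1-ol | C=CC(O)c1ccc(O[Si](C)(C)C(C)(C)C)c(O[Si](C)(C)C(C)(C)C)c1 | intermediate
5 | 1-[3,4-bis(tert-butyldimethylsilyloxy)phenyl]prop-2-en-1-one | C=CC(=O)c1ccc(O[Si](C)(C)C(C)(C)C)c(O[Si](C)(C)C(C)(C)C)c1 | intermediate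
6 | 2-(trimethylsilyl)ethanol | OCC[Si](C)(C)C | starting material
7 | lithium 2-(trimethylsilyl)ethoxide | [Li+].[O-]CC[Si](C)(C)C | intermediate
8 | 1-bromo-4-fluoro-2-methoxybenzene | COc1cc(F)ccc1Br | starting material
9 | prenyl bromide (1-bromo-3-methylbut-2-ene) | CC(C)=CCBr | starting material
10 | (3-bromo-6-fluoro-2-methoxyphenyl)lithium (lithium at C3) | COc1c([Li])c(F)ccc1Br | intermediate
11 | 1-bromo-2-methoxy-3,4-didehydrobenzene (4-bromo-3-methoxybenzyne) | COC1=C(Br)C=CC#C1 | intermediate
12 | {3-bromo-2-methoxy-6-[2-(trimethylsilyl)ethoxy]phenyl}lithium (lithium at C3) | COc1c(Br)ccc(OCC[Si](C)(C)C)c1[Li] | intermediate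
13 | {3-bromo-2-methoxy-6-[2-(trimethylsilyl)ethoxy]phenyl}copper | COc1c(Br)ccc(OCC[Si](C)(C)C)c1[Cu] | intermediate
14 | 1-bromo-2-methoxy-3-(3-methylbut-2-en-1-yl)-4-[2-(trimethylsilyl)ethoxy]benzene | COc1c(Br)ccc(OCC[Si](C)(C)C)c1CC=C(C)C | intermediate
15 | (E)-1-[3,4-bis(tert-butyldimethylsilyloxy)phenyl]-3-{2-methoxy-3-(3-methylbut-2-en-1-yl)-4-[2-(trimethylsilyl)ethoxy]phenyl}prop-2-en-1-one | COc1c(/C=C/C(=O)c2ccc(O[Si](C)(C)C(C)(C)C)c(O[Si](C)(C)C(C)(C)C)c2)ccc(OCC[Si](C)(C)C)c1CC=C(C)C | intermediate
16 | Licoagrochalcone C, (E)-1-(3,4-dihydroxyphenyl)-3-[4-hydroxy-2-methoxy-3-(3-methylbut-2-en-1-yl)phenyl]prop-2-en-1-one | COc1c(/C=C/C(=O)c2ccc(O)c(O)c2)ccc(O)c1CC=C(C)C | target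

**Step count**

Total steps: 7. Longest linear sequence: 5 steps (steps 1, 2, 3, 6, 7); the ring B branch (steps 4, 5, 6, 7) has 4.

**Steps most likely to fail**

Step 5 (carries the label). The aggregated lithium alkoxide may add to the aryne more slowly than the aryllithium precursor or the amide base does, so that the aryne is lost to self-arylation or amination. Part of the prenyl bromide may also be diverted by the surplus alkoxide. The fallback uses known chemistry and sets out from 6. Mitsunobu etherification of commercial 4-bromo-3-methoxyphenol (COc1cc(O)ccc1Br) with 6 (PPh3, diisopropyl azodicarboxylate, THF, 0 °C → rt) should give 1-bromo-2-methoxy-4-[2-(trimethylsilyl)ethoxy]benzene F1, which already holds the C4 oxygen and the C1 bromine. Deprotonation of F1 at C3, the position between the two ether oxygens, with LiNC9H18 (THF, −78 → −40 °C; a lithium amide leaves the bromide alone where an alkyllithium would exchange it) gives aryllithium 12. There the fallback comes back to the route, and CuBr·SMe2 and 9 as in step 5 lead on to 14.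

Step 6. Oxidative addition into the electron-rich, ortho-substituted aryl bromide may be slow, and the aryl vinyl ketone may oligomerise in the meantime under heat and base. The fallback avoids palladium and sets out from 14.
- Bromine–lithium exchange (n-BuLi, THF, −78 °C) gives {2-methoxy-3-(3-methylbut-2-en-1-yl)-4-[2-(trimethylsilyl)ethoxy]phenyl}lithium F2, which is formylated with DMF to 2-methoxy-3-(3-methylbut-2-en-1-yl)-4-[2-(trimethylsilyl)ethoxy]benzaldehyde F3.
- Commercial 3,4-dihydroxyacetophenone is silylated (TBSCl, imidazole, DMF) to 1-[3,4-bis(tert-butyldimethylsilyloxy)phenyl]ethanone F4, and LiN(SiMe3)2 (THF, −78 °C) converts it into lithium 1-[3,4-bis(tert-butyldimethylsilyloxy)phenyl]ethen-1-olate F5.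
- Directed aldol addition of F5 to F3 gives racemic 1-[3,4-bis(tert-butyldimethylsilyloxy)phenyl]-3-hydroxy-3-{2-methoxy-3-(3-methylbut-2-en-1-yl)-4-[2-(trimethylsilyl)ethoxy]phenyl}propan-1-one F6.
- MsCl and Et3N (CH2Cl2, 0 °C → rt) form the racemic 3-methanesulfonyloxy derivative of that ketone F7, which eliminates in the same flask (E1cB) to the E enone 15, where the fallback rejoins the route.

Step 7. β-Elimination of the trimethylsilylethyl ether may remain incomplete at temperatures the base-sensitive, oxidisable catechol chalcone tolerates, and prolonged exposure to basic fluoride may degrade the enone. The fallback moves the difficult cleavage to a robust intermediate and sets out from 14.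
- CsF in DMF at 110 °C removes the silylethyl group to give 4-bromo-3-methoxy-2-(3-methylbut-2-en-1-yl)phenol F8.
- Silylation (TBSCl, imidazole, DMF) gives [4-bromo-3-methoxy-2-(3-methylbut-2-en-1-yl)phenoxy](tert-butyl)dimethylsilane F9.
- Heck coupling of F9 with 5 under the conditions of step 6 gives (E)-1-[3,4-bis(tert-butyldimethylsilyloxy)phenyl]-3-[4-(tert-butyldimethylsilyloxy)-2-methoxy-3-(3-methylbut-2-en-1-yl)phenyl]prop-2-en-1-one F10.
- The three aryl silyl ethers of F10 are then cleaved at 0 °C with Bu4NF buffered by AcOH in THF, which comes back to the route at 16.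

**Further compounds**

F1 | step 5 | 1-bromo-2-methoxy-4-[2-(trimethylsilyl)ethoxy]benzene | COc1cc(OCC[Si](C)(C)C)ccc1Br
F2 | step 6 | {2-methoxy-3-(3-methylbut-2-en-1-yl)-4-[2-(trimethylsilyl)ethoxy]phenyl}lithium | COc1c([Li])ccc(OCC[Si](C)(C)C)c1CC=C(C)C
F3 | step 6 | 2-methoxy-3-(3-methylbut-2-en-1-yl)-4-[2-(trimethylsilyl)ethoxy]benzaldehyde | COc1c(C=O)ccc(OCC[Si](C)(C)C)c1CC=C(C)C
F4 | step 6 | 1-[3,4-bis(tert-butyldimethylsilyloxy)phenyl]ethanone | CC(=O)c1ccc(O[Si](C)(C)C(C)(C)C)c(O[Si](C)(C)C(C)(C)C)c1
F5 | step 6 | lithium 1-[3,4-bis(tert-butyldimethylsilyloxy)phenyl]ethen-1-olate | [Li]OC(=C)c1ccc(O[Si](C)(C)C(C)(C)C)c(O[Si](C)(C)C(C)(C)C)c1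
F6 | step 6 | racemic 1-[3,4-bis(tert-butyldimethylsilyloxy)phenyl]-3-hydroxy-3-{2-methoxy-3-(3-methylbut-2-en-1-yl)-4-[2-(trimethylsilyl)ethoxy]phenyl}propan-1-one | COc1c(C(O)CC(=O)c2ccc(O[Si](C)(C)C(C)(C)C)c(O[Si](C)(C)C(C)(C)C)c2)ccc(OCC[Si](C)(C)C)c1CC=C(C)C
F7 | step 6 | racemic 3-[3,4-bis(tert-butyldimethylsilyloxy)phenyl]-1-{2-methoxy-3-(3-methylbut-2-en-1-yl)-4-[2-(trimethylsilyl)ethoxy]phenyl}-3-oxopropyl methanesulfonate | COc1c(C(CC(=O)c2ccc(O[Si](C)(C)C(C)(C)C)c(O[Si](C)(C)C(C)(C)C)c2)OS(C)(=O)=O)ccc(OCC[Si](C)(C)C)c1CC=C(C)C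
F8 | step 7 | 4-bromo-3-methoxy-2-(3-methylbut-2-en-1-yl)phenol | COc1c(Br)ccc(O)c1CC=C(C)C
F9 | step 7 | [4-bromo-3-methoxy-2-(3-methylbut-2-en-1-yl)phenoxy](tert-butyl)dimethylsilane | COc1c(Br)ccc(O[Si](C)(C)C(C)(C)C)c1CC=C(C)C
F10 | step 7 | (E)-1-[3,4-bis(tert-butyldimethylsilyloxy)phenyl]-3-[4-(tert-butyldimethylsilyloxy)-2-methoxy-3-(3-methylbut-2-en-1-yl)phenyl]prop-2-en-1-one | COc1c(/C=C/C(=O)c2ccc(O[Si](C)(C)C(C)(C)C)c(O[Si](C)(C)C(C)(C)C)c2)ccc(O[Si](C)(C)C(C)(C)C)c1CC=C(C)C
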